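**Retrosynthetic overview**
- Last bond: Sonogashira union of an alkynyl 1,2-dioxane core with a C11 (E)-iodo-diene made by Takai olefination.
- The only ring, the 1,2-dioxane, is closed in the step before that: acid methanolysis of a (3S)-β-peroxy keto acid forms the C6 methyl peroxyketal (thermodynamic OMe) and the methyl ester together.
- The C3–O stereocentre comes from an amine-catalysed asymmetric conjugate peroxidation of an (E)-6-oxo-2-enal, followed by Pinnick oxidation.
- The keto-enal comes from a Wittig extension of a 4-oxoaldehyde whose C5–C6 bond is made by acylating a masked propanal β-anion (homoenolate) with a C6 alkynoyl chloride; both carbons are natively electrophilic.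

Assumption: all starting materials are bought as such (the acetal Grignard as its commercial THF solution, the C10 enal as the aroma chemical); locants follow the target ring, O1–O2–C3 (acetate arm)–C4–C5–C6 (OMe, side chain).

**Step 1**
Reactants: 1 hex-5-ynoic acid; 2 [2-(1,3-dioxolan-2-yl)ethyl]magnesium bromide
Product: 4 1-(1,3-dioxolan-2-yl)oct-7-yn-3-one, via hex-5-ynoyl chloride 3 (not isolated)
Conditions: (COCl)2, DMF (cat.), CH2Cl2, 0 °C to rt, evaporate; then 2 (1.05 equiv), CuI (5 mol%), THF, −78 °C
Reagents that add atoms: oxalyl chloride, O=C(Cl)C(=O)Cl (supplies the Cl of 3)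
Why: Homoenolate acylation (copper-catalysed Grignard ketone synthesis): the acetal Grignard is a propanal β-anion equivalent that attacks the acyl chloride carbon, and at −78 °C this outruns over-addition and deprotonation of the terminal alkyne; no stereocenter is formed.

**Step 2**
Reactants: 4 1-(1,3-dioxolan-2-yl)oct-7-yn-3-one; 5 (triphenylphosphoranylidene)acetaldehyde
Product: 7 (2E)-6-oxoundec-2-en-10-ynal, via 4-oxonon-8-ynal 6 (not isolated)
Conditions: 1 M HCl, THF, rt, extract; then 5 (1.2 equiv), PhMe, 80 °C
Reagents that add atoms: water, O (supplies the aldehyde O of 6)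
Why: Acetal hydrolysis then Wittig olefination with the stabilised formylmethylene ylide, which attacks only the aldehyde (not the ketone) and gives the (E)-enal.

**Step 3**
Reactants: 8 2,3-dimethylbut-2-ene
Product: 9 2-hydroperoxy-2-methoxypropane
Conditions: O3, MeOH/CH2Cl2, −78 °C
Reagents that add atoms: ozone, [O-][O+]=O; methanol, CO
Why: Ozonolysis in methanol: the Criegee carbonyl oxide of acetone is trapped by MeOH as the α-methoxy hydroperoxide, a protected form of H2O2; no stereocenter.

**Step 4**
Reactants: 7 (2E)-6-oxoundec-2-en-10-ynal; 9 2-hydroperoxy-2-methoxypropane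
Product: 11 (3S)-3-[(2-methoxypropan-2-yl)peroxy]-6-oxoundec-10-ynoic acid, via (3S)-3-[(2-methoxypropan-2-yl)peroxy]-6-oxoundec-10-ynal 10 (not isolated)
Conditions: (R)-2-{bis[3,5-bis(trifluoromethyl)phenyl][(trimethylsilyl)oxy]methyl}pyrrolidine (10 mol%), 9 (1.5 equiv), PhMe, 0 °C; then NaClO2, NaH2PO4, 2-methylbut-2-ene, t-BuOH/H2O, 0 °C; acid isolated by NaHCO3 extraction
Reagents that add atoms: sodium chlorite, [Na+].[O-]Cl=O
Why: Iminium-catalysed asymmetric peroxy-Michael addition to the (E)-enal, in which the (R)-diarylprolinol silyl ether blocks the Re face of C3 so the hydroperoxide adds to the Si face and sets (3S) (sense assigned from the standard shielding model), followed by Pinnick oxidation of the crude aldehyde, which leaves peroxide, ketone and alkyne untouched.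

**Step 5**
Reactants: 11 (3S)-3-[(2-methoxypropan-2-yl)peroxy]-6-oxoundec-10-ynoic acid
Product: 12 methyl 2-[(3S,6R)-6-methoxy-6-(pent-4-yn-1-yl)-1,2-dioxan-3-yl]acetate
Conditions: TsOH·H2O (10 mol%), MeOH, 3 Å sieves, rt to 35 °C
Reagents that add atoms: methanol, CO
Why: Acid-catalysed methanolysis cascade (Fischer esterification, cleavage of the 2-methoxyprop-2-yl peroxyketal to the C3 hydroperoxide, six-membered peroxyhemiketalisation onto C6 and methanol exchange through the peroxycarbenium ion): C3 is untouched and C6 settles under thermodynamic control with OMe axial (anomeric effect) and both carbon arms equatorial, which is (6R), cis to the acetate arm; the minor C6 epimer is separated and re-equilibrated.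

**Step 6**
Reactants: 13 dec-9-enal
Product: 14 (1E)-1-iodoundeca-1,10-diene
Conditions: CrCl2 (6 equiv), CHI3 (2 equiv), THF/1,4-dioxane, 0 °C to rt
Reagents that add atoms: iodoform, IC(I)I
Why: Takai olefination: the geminal dichromium species formed from CHI3 and divalent chromium adds to the aldehyde and eliminates to the (E)-iodoalkene (dioxane raises E:Z; the minor Z isomer is removed on AgNO3-silica), and the terminal alkene is inert.

**Step 7**
Reactants: 12 methyl 2-[(3S,6R)-6-methoxy-6-(pent-4-yn-1-yl)-1,2-dioxan-3-yl]acetate; 14 (1E)-1-iodoundeca-1,10-diene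
Product: 15 methyl 2-[(3S,6R)-6-[(6E)-hexadeca-6,15-dien-4-yn-1-yl]-6-methoxy-1,2-dioxan-3-yl]acetate
Conditions: PdCl2(PPh3)2 (5 mol%), CuI (10 mol%), Et3N, THF, rt
Reagents that add atoms: none
Why: Sonogashira coupling: zerovalent palladium inserts into the C–I bond with retention of the E geometry and couples with the copper acetylide of 12, and these neutral room-temperature conditions are expected to spare the dialkyl peroxyketal; neither stereocenter is touched.

**Compound list**
1 | hex-5-ynoic acid | C#CCCCC(=O)O | starting material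
2 | [2-(1,3-dioxolan-2-yl)ethyl]magnesium bromide | Br[Mg]CCC1OCCO1 | starting material
3 | hex-5-ynoyl chloride | C#CCCCC(=O)Cl | intermediate
4 | 1-(1,3-dioxolan-2-yl)oct-7-yn-3-one | C#CCCCC(=O)CCC1OCCO1 | intermediate
5 | (triphenylphosphoranylidene)acetaldehyde | O=CC=P(c1ccccc1)(c1ccccc1)c1ccccc1 | starting material
6 | 4-oxonon-8-ynal | C#CCCCC(=O)CCC=O | intermediate
7 | (2E)-6-oxoundec-2-en-10-ynal | C#CCCCC(=O)CC/C=C/C=O | intermediate
8 | 2,3-dimethylbut-2-ene | CC(C)=C(C)C | starting material
9 | 2-hydroperoxy-2-methoxypropane | COC(C)(C)OO | intermediate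
10 | (3S)-3-[(2-methoxypropan-2-yl)peroxy]-6-oxoundec-10-ynal | C#CCCCC(=O)CC[C@@H](CC=O)OOC(C)(C)OC | intermediate
11 | (3S)-3-[(2-methoxypropan-2-yl)peroxy]-6-oxoundec-10-ynoic acid | C#CCCCC(=O)CC[C@@H](CC(=O)O)OOC(C)(C)OC | intermediate
12 | methyl 2-[(3S,6R)-6-methoxy-6-(pent-4-yn-1-yl)-1,2-dioxan-3-yl]acetate | C#CCCC[C@]1(OC)CC[C@@H](CC(=O)OC)OO1 | intermediate
13 | dec-9-enal | C=CCCCCCCCC=O | starting material
14 | (1E)-1-iodoundeca-1,10-diene | C=CCCCCCCC/C=C/I | intermediate
15 | methyl 2-[(3S,6R)-6-[(6E)-hexadeca-6,15-dien-4-yn-1-yl]-6-methoxy-1,2-dioxan-3-yl]acetate | C=CCCCCCCC/C=C/C#CCCC[C@]1(OC)CC[C@@H](CC(=O)OC)OO1 | target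

**Totals**
Total step count: 7. Longest linear sequence: 5 (steps 1, 2, 4, 5, 7); steps 3 and 6 are side branches.

**Three steps most likely to fail**

Step 4 (asymmetric peroxidation and oxidation). The risks are amine-mediated epoxide formation, intramolecular aldol of the enamine onto the C6 ketone, and insufficient ee. The fallback sets out from 4 and returns at 12, and gives up catalytic asymmetric induction in favour of resolution. Compound 4 is hydrolysed to 6 as in step 2 but olefinated with methyl (triphenylphosphoranylidene)acetate to give methyl (2E)-6-oxoundec-2-en-10-ynoate F1. H2O2·urea with Sc(OTf)3 in MeOH converts the ketone into methyl (2E)-6-hydroperoxy-6-methoxyundec-2-en-10-ynoate F2. Et2NH in CF3CH2OH closes the ring by intramolecular peroxy-Michael addition, and TsOH in MeOH equilibrates C6 to racemic cis methyl 2-[6-methoxy-6-(pent-4-yn-1-yl)-1,2-dioxan-3-yl]acetate F3. Preparative HPLC on a chiral stationary phase then gives 12.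

Step 5 (one-pot esterification and peroxyketal closure). The risks are incomplete esterification, acid-induced loss of the free hydroperoxide, and a poor C6 ratio. The fallback sets out from 11 and returns at 12, replacing the protic equilibrium by an aprotic, kinetic closure. TMSCHN2 in MeOH/PhMe gives methyl (3S)-3-[(2-methoxypropan-2-yl)peroxy]-6-oxoundec-10-ynoate F4. Noyori-type ketalisation (MeOSiMe3, cat. TMSOTf, CH2Cl2, −78 °C) generates the C6 methoxycarbenium ion, which is captured by the peroxide oxygen while the 2-methoxyprop-2-yl cation leaves, giving 12 without water or a free hydroperoxide.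

Step 7 (Sonogashira on the peroxide). The risks are O–O reduction by phosphine, copper or zerovalent palladium, and amine-induced ring opening next to the ester. The fallback sets out from 7 (with 14) and returns at 15, making the enyne before any O–O bond exists. Compounds 7 and 14 are coupled under the step 7 conditions to give (2E,12E)-6-oxodocosa-2,12,21-trien-10-ynal F5. Step 4 run on this full-chain enal gives (3S,12E)-3-[(2-methoxypropan-2-yl)peroxy]-6-oxodocosa-12,21-dien-10-ynal F6 and, after Pinnick oxidation, (3S,12E)-3-[(2-methoxypropan-2-yl)peroxy]-6-oxodocosa-12,21-dien-10-ynoic acid F7. The step 5 methanolysis then closes the dioxane to give 15 directly.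

**Further compounds**
F1 | step 4 | methyl (2E)-6-oxoundec-2-en-10-ynoate | C#CCCCC(=O)CC/C=C/C(=O)OC
F2 | step 4 | methyl (2E)-6-hydroperoxy-6-methoxyundec-2-en-10-ynoate (racemic) | C#CCCCC(OC)(OO)CC/C=C/C(=O)OC
F3 | step 4 | methyl 2-[6-methoxy-6-(pent-4-yn-1-yl)-1,2-dioxan-3-yl]acetate (racemic, cis) | C#CCCCC1(OC)CCC(CC(=O)OC)OO1
F4 | step 5 | methyl (3S)-3-[(2-methoxypropan-2-yl)peroxy]-6-oxoundec-10-ynoate | C#CCCCC(=O)CC[C@@H](CC(=O)OC)OOC(C)(C)OC
F5 | step 7 | (2E,12E)-6-oxodocosa-2,12,21-trien-10-ynal | C=CCCCCCCC/C=C/C#CCCCC(=O)CC/C=C/C=O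
F6 | step 7 | (3S,12E)-3-[(2-methoxypropan-2-yl)peroxy]-6-oxodocosa-12,21-dien-10-ynal | C=CCCCCCCC/C=C/C#CCCCC(=O)CC[C@@H](CC=O)OOC(C)(C)OC
F7 | step 7 | (3S,12E)-3-[(2-methoxypropan-2-yl)peroxy]-6-oxodocosa-12,21-dien-10-ynoic acid | C=CCCCCCCC/C=C/C#CCCCC(=O)CC[C@@H](CC(=O)O)OOC(C)(C)OC
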